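**Plan**
1. Target 17 is 7,8,3'-trihydroxy-6,4',5'-trimethoxyisoflavone. The three phenols are masked as benzyl ethers. The retrosynthesis then cuts C4–C4a (aryl ketone bond of ring C), O1–C2 (aryl vinyl ether), C2–C3 (formyl carbon) and C3–C4 (one-carbon homologation of the ring B aldehyde).
2. Enabling feature: C8 of ring A bears oxygen, so C4a is the only unsubstituted carbon next to O1. C4a sits para to the oxygen on C7, and the short O1–C2=C3 link lets the acyl carbon C4 reach C4a but not C5.
3. Forward, rings A and B are bought as benzaldehydes. The ring A aldehyde is benzylated and degraded to a phenol. The ring B aldehyde is benzylated, homologated to the arylacetate, formylated and tosylated.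
4. The phenoxide displaces the tosylate (O1–C2) and saponification frees the acrylic acid. Ring C, the only ring built, is closed last by intramolecular Friedel–Crafts acylation, and hydrogenolysis ends the route.
5. The target has no stereocentre. Only the C2=C3 geometry matters: it is set Z by tosylation of a lithium-chelated enolate, kept in the substitution, and absorbed into ring C.

Key step: step 10

Assumption: compounds 11–15 are drawn as the Z isomers that ring closure needs; these push–pull alkenes are configurationally labile under acid, so any E component would be carried forward and not separated.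

Step 1
Reactants: 1 2,3-dihydroxy-4-methoxybenzaldehyde
Product: 2 2,3-bis(benzyloxy)-4-methoxybenzaldehyde
Conditions: BnBr, K2CO3, DMF, 60 °C
Reagents that add atoms: benzyl bromide, BrCc1ccccc1
Why: Williamson etherification, in which carbonate deprotonates both phenols (the chelated 2-OH needs the warm DMF), the phenoxides displace bromide, and the non-enolisable aldehyde is untouched.

Step 2
Reactants: 2 2,3-bis(benzyloxy)-4-methoxybenzaldehyde
Product: 4 2,3-bis(benzyloxy)-4-methoxyphenol, via aryl formate 3 (not isolated)
Conditions: mCPBA, CH2Cl2, 0 °C to rt; then MeOH, Et3N (cat.), rt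
Reagents that add atoms: mCPBA, OOC(=O)c1cccc(Cl)c1
Why: Baeyer–Villiger oxidation in its Dakin-type sense, in which the aryl group, enriched by ortho and para alkoxy donors, migrates in the Criegee adduct in preference to hydride, and base-catalysed transesterification with methanol strips formate 3 to the phenol without touching the ethers.

Step 3
Reactants: 5 3-hydroxy-4,5-dimethoxybenzaldehyde
Product: 6 3-(benzyloxy)-4,5-dimethoxybenzaldehyde
Conditions: BnBr, K2CO3, DMF, rt to 60 °C
Reagents that add atoms: benzyl bromide, BrCc1ccccc1
Why: Williamson etherification of the single free phenol, chosen so that all three masked hydroxyls of the target fall in one final hydrogenolysis.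

Step 4
Reactants: 6 3-(benzyloxy)-4,5-dimethoxybenzaldehyde; 7 methyl (methylsulfinyl)methyl sulfide (FAMSO)
Product: 8 1-(benzyloxy)-2,3-dimethoxy-5-[2-(methylsulfanyl)-2-(methylsulfinyl)ethenyl]benzene
Conditions: benzyltrimethylammonium hydroxide (Triton B, cat.), THF, reflux
Reagents that add atoms: none
Why: Knoevenagel-type condensation, in which the carbanion of 7, stabilised by both sulfur groups, adds to the aldehyde and water is lost, installing the future C4 carbon at the carboxylic acid oxidation level.

Step 5
Reactants: 8 1-(benzyloxy)-2,3-dimethoxy-5-[2-(methylsulfanyl)-2-(methylsulfinyl)ethenyl]benzene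
Product: 9 methyl 2-[3-(benzyloxy)-4,5-dimethoxyphenyl]acetate
Conditions: HCl in MeOH, rt to 50 °C
Reagents that add atoms: methanol, CO
Why: Acid-catalysed alcoholysis of a ketene dithioacetal S-oxide (a Pummerer-related, redox-neutral process), in which protonation at the benzylic carbon, addition of methanol and expulsion of both sulfur groups should give the arylacetic ester, while aryl benzyl and methyl ethers tolerate methanolic HCl.

Step 6
Reactants: 9 methyl 2-[3-(benzyloxy)-4,5-dimethoxyphenyl]acetate; 10 methyl formate
Product: 11 methyl (Z)-2-[3-(benzyloxy)-4,5-dimethoxyphenyl]-3-hydroxyacrylate (hydrogen-bonded enol of the α-formyl ester)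
Conditions: NaH, HCO2Me (excess), THF, 0 °C to rt; then 1 M HCl
Reagents that add atoms: none
Why: Crossed Claisen condensation, in which only 9 can form an enolate, the formate is the reactive non-enolisable acceptor, and formation of the sodium salt of 11 pulls the equilibrium over and brings in C2.

Step 7
Reactants: 11 methyl (Z)-2-[3-(benzyloxy)-4,5-dimethoxyphenyl]-3-hydroxyacrylate
Product: 12 methyl (Z)-2-[3-(benzyloxy)-4,5-dimethoxyphenyl]-3-(tosyloxy)acrylate
Conditions: TsCl, N-methylimidazole, LiOH, CH2Cl2, 0 °C to rt
Reagents that add atoms: p-toluenesulfonyl chloride, Cc1ccc(cc1)S(=O)(=O)Cl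
Why: O-Sulfonylation of a β-dicarbonyl enolate, in which N-methylimidazole turns TsCl into a reactive N-sulfonylimidazolium salt and lithium holds the enolate oxygen and the ester carbonyl in a chelate, so that the tosyloxy group should end cis to the ester (Z).

Step 8
Reactants: 4 2,3-bis(benzyloxy)-4-methoxyphenol; 12 methyl (Z)-2-[3-(benzyloxy)-4,5-dimethoxyphenyl]-3-(tosyloxy)acrylate
Product: 13 methyl (Z)-3-[2,3-bis(benzyloxy)-4-methoxyphenoxy]-2-[3-(benzyloxy)-4,5-dimethoxyphenyl]acrylate
Conditions: Cs2CO3, MeCN, 0 °C to rt
Reagents that add atoms: none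
Why: Nucleophilic vinylic substitution by addition–elimination, in which the phenoxide adds to the unhindered β-carbon, the ester- and aryl-stabilised carbanion expels tosylate (normally with retention of geometry), and the oxygen-centred bond formation keeps the ring carbons of 4 away from the formyl carbon, which shuts off a Pechmann-type coumarin path.

Step 9
Reactants: 13 methyl (Z)-3-[2,3-bis(benzyloxy)-4-methoxyphenoxy]-2-[3-(benzyloxy)-4,5-dimethoxyphenyl]acrylate
Product: 14 (Z)-3-[2,3-bis(benzyloxy)-4-methoxyphenoxy]-2-[3-(benzyloxy)-4,5-dimethoxyphenyl]acrylic acid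
Conditions: LiOH, THF–MeOH–H2O, rt to 40 °C; then 1 M HCl, 0 °C
Reagents that add atoms: lithium hydroxide, [Li+].[OH-]
Why: Saponification by acyl–oxygen cleavage, routine for 3-aryloxyacrylates and aryloxyfumarates, with cold and brief acidification so that the push–pull enol ether is not hydrolysed.

Step 10
Reactants: 14 (Z)-3-[2,3-bis(benzyloxy)-4-methoxyphenoxy]-2-[3-(benzyloxy)-4,5-dimethoxyphenyl]acrylic acid
Product: 16 7,8-bis(benzyloxy)-3-[3-(benzyloxy)-4,5-dimethoxyphenyl]-6-methoxy-4H-chromen-4-one, via mixed trifluoroacetic anhydride 15 (not isolated)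
Conditions: (CF3CO)2O, CH2Cl2 (high dilution), 0 °C to rt
Reagents that add atoms: trifluoroacetic anhydride, O=C(OC(=O)C(F)(F)F)C(F)(F)F (its CF3CO group is held only by intermediate 15 and is absent from 16)
Why: Trifluoroacetic anhydride converts 14 into mixed anhydride 15, whose ionisation, helped by the trifluoroacetic acid released, gives an acyl cation stabilised by the enol-ether oxygen; C4a of ring A attacks C4 and proton loss from the arenium ion restores aromaticity (intramolecular Friedel–Crafts acylation). The closest known reaction type is the acid-mediated cyclodehydration of 3-aryloxyacrylic and aryloxyfumaric acids to chromones and chromone-2-carboxylic acids, run here with the mild anhydride activation that is routine for alkoxy-substituted aryl- and aryloxypropanoic acids. Ring C closes in a 6-exo mode at the acyl carbon (the C=O stays outside the new ring, the C4a–C8a arene bond lies inside it), and no stereocentre is created. The only site selectivity needed is C4a over C5: the Z-configured O1–C2=C3 link reaches C4a alone, C8 is blocked by its benzyloxy group, C4a is activated by O1 (ortho) and the C7 oxygen (para), and dilution suppresses intermolecular acylation at C5 or on ring B. Because the cation has ketene–oxocarbenium character (O=C=C3–C2H=O1+), rotation about C2–C3 is easy, so E material should also converge on 16. The absence of a strong Lewis or mineral acid is what should keep the three benzyl ethers in place.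

Step 11
Reactants: 16 7,8-bis(benzyloxy)-3-[3-(benzyloxy)-4,5-dimethoxyphenyl]-6-methoxy-4H-chromen-4-one
Product: 17 7,8-dihydroxy-3-(3-hydroxy-4,5-dimethoxyphenyl)-6-methoxy-4H-chromen-4-one (CNP0115098.0)
Conditions: H2 (1 atm), 10% Pd/C, THF–MeOH, rt
Reagents that add atoms: none
Why: Catalytic hydrogenolysis of the three benzylic C–O bonds, in which methyl ethers are inert and the C2=C3 bond, part of a vinylogous ester, is reduced far more slowly, so the reaction is stopped once three equivalents of hydrogen are consumed.

**Compound list**
1 | 2,3-dihydroxy-4-methoxybenzaldehyde | COc1ccc(C=O)c(O)c1O | starting material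
2 | 2,3-bis(benzyloxy)-4-methoxybenzaldehyde | COc1ccc(C=O)c(OCc2ccccc2)c1OCc1ccccc1 | intermediate
3 | 2,3-bis(benzyloxy)-4-methoxyphenyl formate (not isolated) | COc1ccc(OC=O)c(OCc2ccccc2)c1OCc1ccccc1 | intermediate
4 | 2,3-bis(benzyloxy)-4-methoxyphenol | COc1ccc(O)c(OCc2ccccc2)c1OCc1ccccc1 | intermediate
5 | 3-hydroxy-4,5-dimethoxybenzaldehyde | COc1cc(C=O)cc(O)c1OC | starting material
6 | 3-(benzyloxy)-4,5-dimethoxybenzaldehyde | COc1cc(C=O)cc(OCc2ccccc2)c1OC | intermediate
7 | methyl (methylsulfinyl)methyl sulfide (FAMSO, racemic at sulfur) | CSCS(C)=O | starting material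
8 | 1-(benzyloxy)-2,3-dimethoxy-5-[2-(methylsulfanyl)-2-(methylsulfinyl)ethenyl]benzene (alkene geometry and sulfur configuration uncontrolled, both erased in step 5) | CSC(=Cc1cc(OC)c(OC)c(OCc2ccccc2)c1)S(C)=O | intermediate
9 | methyl 2-[3-(benzyloxy)-4,5-dimethoxyphenyl]acetate | COC(=O)Cc1cc(OC)c(OC)c(OCc2ccccc2)c1 | intermediate
10 | methyl formate | COC=O | starting material
11 | methyl (Z)-2-[3-(benzyloxy)-4,5-dimethoxyphenyl]-3-hydroxyacrylate (enol of the α-formyl ester) | COC(=O)/C(c1cc(OC)c(OC)c(OCc2ccccc2)c1)=C\O | intermediate
12 | methyl (Z)-2-[3-(benzyloxy)-4,5-dimethoxyphenyl]-3-(tosyloxy)acrylate | COC(=O)/C(c1cc(OC)c(OC)c(OCc2ccccc2)c1)=C\OS(=O)(=O)c1ccc(C)cc1 | intermediate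
13 | methyl (Z)-3-[2,3-bis(benzyloxy)-4-methoxyphenoxy]-2-[3-(benzyloxy)-4,5-dimethoxyphenyl]acrylate | COC(=O)/C(c1cc(OCc2ccccc2)c(OC)c(OC)c1)=C\Oc1ccc(OC)c(OCc2ccccc2)c1OCc1ccccc1 | intermediate
14 | (Z)-3-[2,3-bis(benzyloxy)-4-methoxyphenoxy]-2-[3-(benzyloxy)-4,5-dimethoxyphenyl]acrylic acid | OC(=O)/C(c1cc(OCc2ccccc2)c(OC)c(OC)c1)=C\Oc1ccc(OC)c(OCc2ccccc2)c1OCc1ccccc1 | intermediate
15 | (Z)-3-[2,3-bis(benzyloxy)-4-methoxyphenoxy]-2-[3-(benzyloxy)-4,5-dimethoxyphenyl]acrylic trifluoroacetic anhydride (not isolated) | O=C(OC(=O)C(F)(F)F)/C(c1cc(OCc2ccccc2)c(OC)c(OC)c1)=C\Oc1ccc(OC)c(OCc2ccccc2)c1OCc1ccccc1 | intermediate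
16 | 7,8-bis(benzyloxy)-3-[3-(benzyloxy)-4,5-dimethoxyphenyl]-6-methoxy-4H-chromen-4-one | COc1cc2c(=O)c(-c3cc(OCc4ccccc4)c(OC)c(OC)c3)coc2c(OCc2ccccc2)c1OCc1ccccc1 | intermediate
17 | 7,8-dihydroxy-3-(3-hydroxy-4,5-dimethoxyphenyl)-6-methoxy-4H-chromen-4-one | COc1cc2c(=O)c(-c3cc(O)c(OC)c(OC)c3)coc2c(O)c1O | target

Total step count: 11. Longest linear sequence: 9 steps (5 to 17, steps 3–11). The ring A branch (steps 1–2) joins at step 8.

**Steps most likely to fail**

Step 10 (ring closure).
- The donor-stabilised acyl cation may be too weak an electrophile. The C7 oxygen is partly twisted out of conjugation by its two neighbours, and O1 shares its lone pair with the acrylate.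
- Slow closure would leave time for acid-induced loss or migration of benzyl groups, for capture of the cation by the C8 ether oxygen, for intermolecular acylation, and for incomplete E-to-Z equilibration.
- The fallback lowers the oxidation level of the tether and sets out from 14. Homogeneous hydrogenation with Ru(OAc)2(rac-BINAP) under H2 pressure in MeOH leaves benzyl ethers alone and should saturate C2=C3, giving (±)-3-[2,3-bis(benzyloxy)-4-methoxyphenoxy]-2-[3-(benzyloxy)-4,5-dimethoxyphenyl]propanoic acid F1.
- In F1 the acyl cation is no longer conjugated, O1 is a full donor and no alkene geometry exists. Trifluoroacetic anhydride in CH2Cl2 should then effect the standard chroman-4-one closure of a 3-aryloxypropanoic acid, giving (±)-7,8-bis(benzyloxy)-3-[3-(benzyloxy)-4,5-dimethoxyphenyl]-6-methoxychroman-4-one F2.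
- Dehydrogenation of this isoflavanone with DDQ in dioxane brings the route back at 16.

Step 8 (O1–C2 bond).
- The phenoxide may attack sulfur instead of carbon, transferring the sulfonyl group and returning the enolate of 11.
- A long-lived carbanion may also erode the alkene geometry.
- The fallback sets out from 11 and replaces the sulfonate by a halide, which offers carbon as the only electrophilic site. The Vilsmeier reagent made from oxalyl chloride and DMF in CH2Cl2 should give methyl (Z)-3-chloro-2-[3-(benzyloxy)-4,5-dimethoxyphenyl]acrylate F3.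
- F3 is then treated with phenol 4, K2CO3 and catalytic DABCO in DMF, and the route is rejoined at 13.

Step 9 (ester cleavage).
- Hydroxide may add to the β-carbon C2 and expel the phenoxide, reversing step 8, instead of attacking the hindered, vinylogous-carbonate-like ester carbonyl.
- The fallback sets out from 13 and moves the point of attack to the methyl carbon. Nucleophilic dealkylation with LiI in refluxing EtOAc cleaves the O–CH3 bond and leaves the acrylate carbons alone.
- Acidification returns the route at 14. No compound outside the list arises (F0).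

**Further compounds**
F1 | step 10 | (±)-3-[2,3-bis(benzyloxy)-4-methoxyphenoxy]-2-[3-(benzyloxy)-4,5-dimethoxyphenyl]propanoic acid | OC(=O)C(COc1ccc(OC)c(OCc2ccccc2)c1OCc1ccccc1)c1cc(OCc2ccccc2)c(OC)c(OC)c1
F2 | step 10 | (±)-7,8-bis(benzyloxy)-3-[3-(benzyloxy)-4,5-dimethoxyphenyl]-6-methoxychroman-4-one | COc1cc2C(=O)C(COc2c(OCc2ccccc2)c1OCc1ccccc1)c1cc(OCc2ccccc2)c(OC)c(OC)c1
F3 | step 8 | methyl (Z)-3-chloro-2-[3-(benzyloxy)-4,5-dimethoxyphenyl]acrylate | COC(=O)/C(c1cc(OCc2ccccc2)c(OC)c(OC)c1)=C\Cl
F0 | step 9 | none | none
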